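The cyclohexane ring is numbered C1 (CH carrying the side chain), C2 (methylidene carbon), C3 (allylic CHBr), C4, C5 (CHBr) and C6 (CMe2); the ring closure makes the C1–C6 bond. The key step exploits the C5 bromide sitting next to the quaternary C6: an acyclic, enantiopure β-bromo tertiary trifluoroacetate ionises to a bromine-bridged cation at C6, which the γ-carbon of an (E)-allylsilane captures. One operation closes the ring, relays the C5 configuration to C1 through a chair transition state and leaves the C2 methylidene regiospecifically. The precursor is built from (S)-linalool by two stereodefined cross-couplings; the C3 bromide follows by allylic hydroxylation and inversion.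

Key step: step 8

Assumption: (S)-(+)-linalool of high enantiomeric purity and the L-fructose-derived antipode of the Shi ketone are taken as purchasable; this ketone is taken to give the (S)-epoxide of an R–CH=CMe2 olefin, the mirror image of the (R)-epoxide formed with the D-fructose ketone.

Step 1
Reactants: 1 (S)-(+)-linalool
Product: 2 (3S)-3,7-dimethyl-3-(triethylsilyloxy)octa-1,6-diene
Conditions: Et3SiOTf, 2,6-lutidine, CH2Cl2, −78 to 0 °C
Reagents that add atoms: triethylsilyl trifluoromethanesulfonate, CC[Si](CC)(CC)OS(=O)(=O)C(F)(F)F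
Why: Silyl triflate with a hindered base silylates the tertiary allylic alcohol (silyl ether protection) so that this oxygen can be neither acylated nor ionised later, and the stereocentre is untouched.

Step 2
Reactants: 2 (3S)-3,7-dimethyl-3-(triethylsilyloxy)octa-1,6-diene
Product: 4 (4S)-4-methyl-4-(triethylsilyloxy)hex-5-enal, via ozonide 3 (not isolated)
Conditions: O3 (1 equiv), CH2Cl2, −78 °C; then Me2S, −78 to 23 °C
Reagents that add atoms: ozone, [O-][O+]=O
Why: Chemoselective ozonolysis with reductive work-up should cleave only the electron-rich trisubstituted alkene, because it reacts with ozone far faster than the monosubstituted vinyl group next to the quaternary carbon.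

Step 3
Reactants: 4 (4S)-4-methyl-4-(triethylsilyloxy)hex-5-enal
Product: 5 (3S)-7,7-dibromo-3-methyl-3-(triethylsilyloxy)hepta-1,6-diene
Conditions: CBr4, PPh3, Zn, CH2Cl2, 23 °C; then 4, 0 to 23 °C
Reagents that add atoms: tetrabromomethane, BrC(Br)(Br)Br
Why: Corey–Fuchs dibromo-olefination (zinc-modified, so that no HBr is formed) should convert the aldehyde into the 1,1-dibromoalkene without affecting the silyl ether.

Step 4
Reactants: 5 (3S)-7,7-dibromo-3-methyl-3-(triethylsilyloxy)hepta-1,6-diene
Product: 6 (3S,6Z)-7-bromo-3-methyl-3-(triethylsilyloxy)-8-(trimethylsilyl)octa-1,6-diene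
Conditions: Me3SiCH2MgCl + ZnCl2, THF, 0 °C (gives Me3SiCH2ZnCl); PdCl2(DPEphos) (3 mol %), THF, 0 to 23 °C
Reagents that add atoms: (trimethylsilyl)methylmagnesium chloride, C[Si](C)(C)C[Mg]Cl
Why: Negishi coupling in which zerovalent palladium inserts into the less hindered C–Br bond trans to the alkyl chain, so the silylmethyl group should enter trans to the chain and leave the remaining bromide cis to it, which fixes the alkene geometry.

Step 5
Reactants: 7 4-methylpenta-1,3-diene
Product: 8 (3S)-3-ethenyl-2,2-dimethyloxirane
Conditions: L-fructose-derived Shi ketone (0.3 equiv), KHSO5 (as 2KHSO5·KHSO4·K2SO4), K2CO3, Bu4NHSO4 (cat.), MeCN/CH2(OMe)2/aq. buffer pH 10.5, −10 to 0 °C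
Reagents that add atoms: potassium peroxymonosulfate, [K+].[O-]S(=O)(=O)OO
Why: Shi asymmetric epoxidation (chiral dioxirane, spiro transition state) should oxidise the more electron-rich trisubstituted double bond of the conjugated diene, and the L-series ketone sets the (S) configuration of the new stereocentre.

Step 6
Reactants: 6 (3S,6Z)-7-bromo-3-methyl-3-(triethylsilyloxy)-8-(trimethylsilyl)octa-1,6-diene; 8 (3S)-3-ethenyl-2,2-dimethyloxirane
Product: 10 (3S,6E,10S)-10,11-epoxy-3,11-dimethyl-3-(triethylsilyloxy)-7-[(trimethylsilyl)methyl]dodeca-1,6-diene, via alkylborane 9 (not isolated)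
Conditions: 8 (1.5 equiv), 9-BBN-H (1.4 equiv), THF, 0 to 23 °C; then 6, PdCl2(dppf) (5 mol %), AsPh3, K3PO4 (3 M aq.), DMF, 23 °C
Reagents that add atoms: none
Why: Anti-Markovnikov hydroboration of the vinyl group followed by B-alkyl Suzuki–Miyaura coupling, which replaces the vinylic bromide with retention of geometry, should place the epoxy-ethyl chain cis to the side chain while the epoxide stereocentre is carried through unchanged.

Step 7
Reactants: 10 (3S,6E,10S)-10,11-epoxy-3,11-dimethyl-3-(triethylsilyloxy)-7-[(trimethylsilyl)methyl]dodeca-1,6-diene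
Product: 11 (3S,6E,10R)-10-bromo-3,11-dimethyl-3-(triethylsilyloxy)-7-[(trimethylsilyl)methyl]dodeca-1,6-dien-11-ol
Conditions: Li2NiBr4 (THF solution), THF, 0 to 23 °C; H2O work-up
Reagents that add atoms: dilithium tetrabromonickelate, [Li+].[Li+].[Ni+2].[Br-].[Br-].[Br-].[Br-]
Why: Regioselective halohydrin formation in which soft bromide opens the trisubstituted epoxide by SN2 attack at its less substituted carbon with inversion, which should give the (R)-bromide next to a tertiary alcohol without touching the allylsilane.

Step 8
Reactants: 11 (3S,6E,10R)-10-bromo-3,11-dimethyl-3-(triethylsilyloxy)-7-[(trimethylsilyl)methyl]dodeca-1,6-dien-11-ol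
Product: 14 triethylsilyl ether of (3S)-5-[(1R,3R)-3-bromo-2,2-dimethyl-6-methylidenecyclohexyl]-3-methylpent-1-en-3-ol, via trifluoroacetate 12 (not isolated), via bromonium ion 13 (not isolated)
Conditions: (CF3CO)2O, pyridine, DMAP (cat.), CH2Cl2, 0 °C; evaporate; (CF3)2CHOH, 2,6-lutidine, 0.01 M, 0 to 23 °C
Reagents that add atoms: none
Why: Acylation gives tertiary trifluoroacetate 12, which in the ionising, non-nucleophilic solvent should heterolyse with anchimeric help from the neighbouring bromine to bromonium ion 13 without loss of configuration at the CHBr carbon; the γ-carbon of the allylsilane opens 13 at its tertiary carbon anti to bromine, and loss of the silyl group from the β-silyl cation leaves the exocyclic methylidene (intramolecular Hosomi–Sakurai-type SE2′ termination). The closest known reaction types are the stereospecific bromonium polyene cyclisation started by solvolysis of an enantioenriched vicinal bromo halide or bromohydrin ester, and the allylsilane-terminated cation–olefin cyclisation. The cyclohexane closes in the 6-endo-trig mode at the alkene (both alkene carbons end in the ring) with exo, Markovnikov opening of the bromonium ion. The new stereocentre, the CH carrying the side chain, is set by the chair transition state: bromine is equatorial, and the chain, which is cis to the tether on the (E)-allylsilane, is forced axial, which gives the 1,3-trans relation to bromine; its absolute sense comes from the (R)-CHBr centre. The step needs ring closure to outrun bromonium transfer, proton loss and ionisation of the tertiary allylic silyl ether; high dilution, lutidine buffering, the nucleophilicity of the allylsilane and the six-membered transition state should secure this.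

Step 9
Reactants: 14 triethylsilyl ether of (3S)-5-[(1R,3R)-3-bromo-2,2-dimethyl-6-methylidenecyclohexyl]-3-methylpent-1-en-3-ol
Product: 15 (3S)-5-[(1R,3R)-3-bromo-2,2-dimethyl-6-methylidenecyclohexyl]-3-methylpent-1-en-3-ol
Conditions: HF·pyridine, pyridine, THF, 0 °C
Reagents that add atoms: none
Why: Fluoride-mediated desilylation under non-basic conditions should free the tertiary alcohol without E2 elimination of the hindered secondary bromide.

Step 10
Reactants: 15 (3S)-5-[(1R,3R)-3-bromo-2,2-dimethyl-6-methylidenecyclohexyl]-3-methylpent-1-en-3-ol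
Product: 16 (1S,3R,5R)-5-bromo-3-[(3S)-3-hydroxy-3-methylpent-4-en-1-yl]-4,4-dimethyl-2-methylidenecyclohexan-1-ol
Conditions: SeO2 (0.3 equiv), t-BuOOH (3 equiv), CH2Cl2, 23 °C
Reagents that add atoms: tert-butyl hydroperoxide, CC(C)(C)OO (net oxygen source, relayed through SeO2, O=[Se]=O)
Why: Riley allylic oxidation (ene reaction at the methylidene, then [2,3]-sigmatropic shift) should hydroxylate the ring CH2 next to the methylidene carbon and not the hindered CH, with oxygen delivered to the face opposite the pseudo-axial side chain, so that the carbinol centre is set trans to it.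

Step 11
Reactants: 16 (1S,3R,5R)-5-bromo-3-[(3S)-3-hydroxy-3-methylpent-4-en-1-yl]-4,4-dimethyl-2-methylidenecyclohexan-1-ol
Product: 17 (3S)-5-[(1S,3R,5R)-3,5-dibromo-2,2-dimethyl-6-methylidenecyclohexyl]-3-methylpent-1-en-3-ol
Conditions: CBr4, PPh3, CH2Cl2, −20 °C
Reagents that add atoms: tetrabromomethane, BrC(Br)(Br)Br
Why: Appel reaction in which bromide displaces the activated secondary allylic oxygen by SN2 with inversion at low temperature, which should give the bromide cis to the side chain while the hindered tertiary alcohol stays untouched.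

Compound list
1 | (S)-(+)-linalool | C=C[C@@](C)(O)CCC=C(C)C | starting material
2 | (3S)-3,7-dimethyl-3-(triethylsilyloxy)octa-1,6-diene | C=C[C@@](C)(O[Si](CC)(CC)CC)CCC=C(C)C | intermediate
3 | ozonide of 2 (3,3-dimethyl-1,2,4-trioxolane at the former trisubstituted alkene) | C=C[C@@](C)(O[Si](CC)(CC)CC)CCC1OOC(C)(C)O1 | intermediate
4 | (4S)-4-methyl-4-(triethylsilyloxy)hex-5-enal | C=C[C@@](C)(O[Si](CC)(CC)CC)CCC=O | intermediate
5 | (3S)-7,7-dibromo-3-methyl-3-(triethylsilyloxy)hepta-1,6-diene | C=C[C@@](C)(O[Si](CC)(CC)CC)CCC=C(Br)Br | intermediate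
6 | (3S,6Z)-7-bromo-3-methyl-3-(triethylsilyloxy)-8-(trimethylsilyl)octa-1,6-diene | C=C[C@@](C)(O[Si](CC)(CC)CC)CC/C=C(\Br)C[Si](C)(C)C | intermediate
7 | 4-methylpenta-1,3-diene | CC(C)=CC=C | starting material
8 | (3S)-3-ethenyl-2,2-dimethyloxirane | C=C[C@@H]1OC1(C)C | intermediate
9 | 9-{2-[(2S)-3,3-dimethyloxiran-2-yl]ethyl}-9-borabicyclo[3.3.1]nonane | B1(CC[C@@H]2OC2(C)C)C2CCCC1CCC2 | intermediate
10 | (3S,6E,10S)-10,11-epoxy-3,11-dimethyl-3-(triethylsilyloxy)-7-[(trimethylsilyl)methyl]dodeca-1,6-diene | C=C[C@@](C)(O[Si](CC)(CC)CC)CC/C=C(/C[Si](C)(C)C)CC[C@@H]1OC1(C)C | intermediate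
11 | (3S,6E,10R)-10-bromo-3,11-dimethyl-3-(triethylsilyloxy)-7-[(trimethylsilyl)methyl]dodeca-1,6-dien-11-ol | C=C[C@@](C)(O[Si](CC)(CC)CC)CC/C=C(/C[Si](C)(C)C)CC[C@@H](Br)C(C)(C)O | intermediate
12 | trifluoroacetate of 11 | C=C[C@@](C)(O[Si](CC)(CC)CC)CC/C=C(/C[Si](C)(C)C)CC[C@@H](Br)C(C)(C)OC(=O)C(F)(F)F | intermediate
13 | bromonium ion from 12, as its trifluoroacetate ion pair | C=C[C@@](C)(O[Si](CC)(CC)CC)CC/C=C(/C[Si](C)(C)C)CC[C@H]1[Br+]C1(C)C.[O-]C(=O)C(F)(F)F | intermediate
14 | triethylsilyl ether of (3S)-5-[(1R,3R)-3-bromo-2,2-dimethyl-6-methylidenecyclohexyl]-3-methylpent-1-en-3-ol | C=C[C@@](C)(O[Si](CC)(CC)CC)CC[C@@H]1C(=C)CC[C@@H](Br)C1(C)C | intermediate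
15 | (3S)-5-[(1R,3R)-3-bromo-2,2-dimethyl-6-methylidenecyclohexyl]-3-methylpent-1-en-3-ol | C=C[C@@](C)(O)CC[C@@H]1C(=C)CC[C@@H](Br)C1(C)C | intermediate
16 | (1S,3R,5R)-5-bromo-3-[(3S)-3-hydroxy-3-methylpent-4-en-1-yl]-4,4-dimethyl-2-methylidenecyclohexan-1-ol | C=C[C@@](C)(O)CC[C@@H]1C(=C)[C@@H](O)C[C@@H](Br)C1(C)C | intermediate
17 | (3S)-5-[(1S,3R,5R)-3,5-dibromo-2,2-dimethyl-6-methylidenecyclohexyl]-3-methylpent-1-en-3-ol | C=C[C@@](C)(O)CC[C@@H]1C(=C)[C@H](Br)C[C@@H](Br)C1(C)C | target

Total step count: 11. Longest linear sequence: 10 (steps 1 to 4 and 6 to 11; step 5 supplies the second fragment).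

Steps most likely to fail

Step 8. The trifluoroacetate may ionise too slowly, or the bromonium ion may lose a proton or be trapped by solvent before the ring closes. The fallback sets out from 11 and changes the way the cation is generated. The tertiary hydroxyl is exchanged for chloride with 1-chloro-N,N,2-trimethylprop-1-en-1-amine in CH2Cl2, which should give the vicinal bromochloride F1 with the CHBr centre unchanged. Chloride abstraction with AgBF4 in CH2Cl2 at −78 °C, buffered with 2,6-di-tert-butylpyridine, should then generate the same bromonium ion in a non-nucleophilic medium, where the allylsilane is the only nucleophile. The route is rejoined at 14.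

Step 10. Oxygen may be delivered to the wrong face of the ring, or over-oxidation to the enone may compete. The fallback sets out from 15 and accepts the epimeric allylic alcohol F2 (hydroxyl cis to the side chain) as the oxidation product. Mitsunobu esterification with 4-nitrobenzoic acid, PPh3 and diisopropyl azodicarboxylate should invert the carbinol centre to give the 4-nitrobenzoate F3. Methanolysis with K2CO3 in MeOH then rejoins the route at 16.

Step 11. Bromide may attack the methylidene carbon (allylic transposition), or the activated allylic oxygen may ionise with loss of configuration. The fallback sets out from 16 and separates activation from displacement. Selective sulfonylation of the secondary hydroxyl with methanesulfonic anhydride and Et3N at −40 °C should give the methanesulfonate F4. Direct SN2 displacement with LiBr in THF/acetone at −20 °C, with inversion, then rejoins the route at 17.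

Further compounds
F1 | step 8 | (3S,6E,10R)-10-bromo-11-chloro-3,11-dimethyl-3-(triethylsilyloxy)-7-[(trimethylsilyl)methyl]dodeca-1,6-diene | C=C[C@@](C)(O[Si](CC)(CC)CC)CC/C=C(/C[Si](C)(C)C)CC[C@@H](Br)C(C)(C)Cl
F2 | step 10 | (1R,3R,5R)-5-bromo-3-[(3S)-3-hydroxy-3-methylpent-4-en-1-yl]-4,4-dimethyl-2-methylidenecyclohexan-1-ol | C=C[C@@](C)(O)CC[C@@H]1C(=C)[C@H](O)C[C@@H](Br)C1(C)C
F3 | step 10 | (1S,3R,5R)-5-bromo-3-[(3S)-3-hydroxy-3-methylpent-4-en-1-yl]-4,4-dimethyl-2-methylidenecyclohexyl 4-nitrobenzoate | C=C[C@@](C)(O)CC[C@@H]1C(=C)[C@@H](OC(=O)c2ccc(cc2)[N+](=O)[O-])C[C@@H](Br)C1(C)C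
F4 | step 11 | (1S,3R,5R)-5-bromo-3-[(3S)-3-hydroxy-3-methylpent-4-en-1-yl]-4,4-dimethyl-2-methylidenecyclohexyl methanesulfonate | C=C[C@@](C)(O)CC[C@@H]1C(=C)[C@@H](OS(C)(=O)=O)C[C@@H](Br)C1(C)C
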